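**Retrosynthetic overview** (bisabolane locants: ring C1(Me)/C2 oxirane, C3, C4 bearing the side chain, C5 O‑acyl, C6 OH; chain C7(=C14H2), C8 OAng, C9, C10/C11 oxirane)
1. Target ⇐ 21 ⇐ 20 ⇐ 17 by desilylation, catalyst‑controlled Shi epoxidation of C10=C11 (second oxirane closed last) and angeloylation of C8–OH.
2. 17 ⇐ C7–C8 disconnection: ligand‑controlled Ni/Cr (Nozaki–Hiyama–Kishi) addition of alkenyl triflate 13 to 4‑methylpent‑3‑enal 15. Enabling feature: the C8 carbinol sits on the inner carbon C7 of the 1,1‑disubstituted C7=C14 alkene, and C7 is bonded to ring carbon C4, so the unit C14=C7(C4)–C8(O) is the retron of a 2‑metallo‑1‑alkene plus aldehyde.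
3. 13 ⇐ methyl ketone 11 ⇐ isopropenyl compound 9: ozonolysis excises the old =CH2 and the old CH3 becomes C14, so (R)‑carvone supplies C1–C7, C14, C15 and the C4 stereocentre.
4. The other ring stereocentres are relayed from C4: C5 (anti enolate hydroxylation, then Mitsunobu inversion that installs the (R)‑2‑methylbutanoate), C6 (Luche reduction), C1 and C2 in one event (OH‑directed epoxidation). Ring order: cyclohexane bought with carvone, C1–C2 oxirane in step 4, C10–C11 oxirane in step 11.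

Key step: step 9

Assumption: (2R)‑2‑methylbutanoic acid, angelic acid, 4‑methylpent‑3‑en‑1‑ol and the D‑fructose‑derived epoxidation ketone are taken as commercial and isomerically pure.

**Step 1**
Reactants: 1 (R)‑(−)‑carvone
Product: 3 (5S,6S)‑6‑hydroxy‑2‑methyl‑5‑(prop‑1‑en‑2‑yl)cyclohex‑2‑en‑1‑one, via potassium dienolate 2 (not isolated)
Conditions: KHMDS, THF, −78 °C; then 2‑(phenylsulfonyl)‑3‑phenyloxaziridine, −78 °C; AcOH quench
Reagents that add atoms: 2‑(phenylsulfonyl)‑3‑phenyloxaziridine, O=S(=O)(N1OC1c1ccccc1)c1ccccc1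
Why: Kinetic α′‑deprotonation gives the cross‑conjugated dienolate, and its electrophilic hydroxylation (Davis enolate oxidation) should occur anti to the adjacent isopropenyl group, setting the C5 hydroxyl trans to the C4 substituent (any cis isomer is removed by chromatography).

**Step 2**
Reactants: 3 (5S,6S)‑6‑hydroxy‑2‑methyl‑5‑(prop‑1‑en‑2‑yl)cyclohex‑2‑en‑1‑one; 4 (2R)‑2‑methylbutanoic acid
Product: 6 (1R,6S)‑3‑methyl‑2‑oxo‑6‑(prop‑1‑en‑2‑yl)cyclohex‑3‑en‑1‑yl (2R)‑2‑methylbutanoate, via alkoxyphosphonium carboxylate 5 (not isolated)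
Conditions: PPh3, DIAD, toluene, 0 °C → rt
Reagents that add atoms: none
Why: Mitsunobu esterification displaces the alkoxyphosphonium by carboxylate in an SN2 step at the carbonyl‑activated C5, so the trans ketol should become the cis α‑acyloxy ketone with the ester installed at the same time; the C4–H is cis to the leaving group and cannot become anti‑periplanar, which should suppress E2 loss.

**Step 3**
Reactants: 6 (1R,6S)‑3‑methyl‑2‑oxo‑6‑(prop‑1‑en‑2‑yl)cyclohex‑3‑en‑1‑yl (2R)‑2‑methylbutanoate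
Product: 7 (1R,2S,6S)‑2‑hydroxy‑3‑methyl‑6‑(prop‑1‑en‑2‑yl)cyclohex‑3‑en‑1‑yl (2R)‑2‑methylbutanoate
Conditions: NaBH4, CeCl3·7H2O, MeOH, −78 °C
Reagents that add atoms: none
Why: Luche 1,2‑reduction; with isopropenyl equatorial and the C5 acyloxy group axial, hydride should add axially and anti to the axial C–O bond (Felkin–Anh and steric control coincide), giving the equatorial C6 alcohol cis to both neighbours, as in the reduction of carvone to cis‑carveol.

**Step 4**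
Reactants: 7 (1R,2S,6S)‑2‑hydroxy‑3‑methyl‑6‑(prop‑1‑en‑2‑yl)cyclohex‑3‑en‑1‑yl (2R)‑2‑methylbutanoate
Product: 8 (1R,2R,3R,4S,6S)‑2‑hydroxy‑1‑methyl‑4‑(prop‑1‑en‑2‑yl)‑7‑oxabicyclo[4.1.0]heptan‑3‑yl (2R)‑2‑methylbutanoate
Conditions: VO(acac)2 (cat.), t‑BuOOH, CH2Cl2, 0 °C → rt
Reagents that add atoms: tert‑butyl hydroperoxide, CC(C)(C)OO
Why: Vanadium‑catalysed hydroxyl‑directed epoxidation delivers oxygen through the vanadate ester to the C1=C2 face syn to the allylic C6–OH, setting C1 and C2 in one event and leaving the non‑allylic isopropenyl alkene untouched.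

**Step 5**
Reactants: 8 (1R,2R,3R,4S,6S)‑2‑hydroxy‑1‑methyl‑4‑(prop‑1‑en‑2‑yl)‑7‑oxabicyclo[4.1.0]heptan‑3‑yl (2R)‑2‑methylbutanoate
Product: 9 (1S,2R,3R,4S,6S)‑1‑methyl‑4‑(prop‑1‑en‑2‑yl)‑2‑(triethylsilyloxy)‑7‑oxabicyclo[4.1.0]heptan‑3‑yl (2R)‑2‑methylbutanoate
Conditions: Et3SiCl, imidazole, DMF, 0 °C → rt
Reagents that add atoms: chlorotriethylsilane, CC[Si](Cl)(CC)CC
Why: Silylation under mild base (no Lewis‑acidic silyl triflate, to spare the oxirane) blocks C6–OH so that the later enolate step cannot trigger acyl migration from the cis C5 ester.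

**Step 6**
Reactants: 9 (1S,2R,3R,4S,6S)‑1‑methyl‑4‑(prop‑1‑en‑2‑yl)‑2‑(triethylsilyloxy)‑7‑oxabicyclo[4.1.0]heptan‑3‑yl (2R)‑2‑methylbutanoate
Product: 11 (1S,2R,3R,4R,6S)‑4‑acetyl‑1‑methyl‑2‑(triethylsilyloxy)‑7‑oxabicyclo[4.1.0]heptan‑3‑yl (2R)‑2‑methylbutanoate, via secondary ozonide 10 (not isolated)
Conditions: O3, CH2Cl2, −78 °C; then PPh3, −78 °C → rt
Reagents that add atoms: ozone, [O-][O+]=O
Why: Ozonolysis with reductive work‑up cleaves the only remaining C=C to the methyl ketone, excising the methylene carbon so that the former methyl can become C14, and the neutral conditions should preserve the epimerisable C4 centre (its descriptor changes to R by priority only).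

**Step 7**
Reactants: 11 (1S,2R,3R,4R,6S)‑4‑acetyl‑1‑methyl‑2‑(triethylsilyloxy)‑7‑oxabicyclo[4.1.0]heptan‑3‑yl (2R)‑2‑methylbutanoate
Product: 13 (1S,2R,3R,4R,6S)‑1‑methyl‑2‑(triethylsilyloxy)‑4‑[1‑(trifluoromethanesulfonyloxy)ethenyl]‑7‑oxabicyclo[4.1.0]heptan‑3‑yl (2R)‑2‑methylbutanoate, via potassium enolate 12 (not isolated)
Conditions: KHMDS (1.05 equiv), THF, −78 °C; then PhNTf2, −78 °C
Reagents that add atoms: N‑phenylbis(trifluoromethanesulfonimide), O=S(=O)(N(c1ccccc1)S(=O)(=O)C(F)(F)F)C(F)(F)F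
Why: Kinetic deprotonation of the methyl ketone at the unhindered CH3 and O‑triflation (kinetic enol triflate formation) should give the 2‑triflyloxy‑1‑alkene without removing the C4–H, which would cause epimerisation or β‑elimination of the C5 ester.

**Step 8**
Reactants: 14 4‑methylpent‑3‑en‑1‑ol
Product: 15 4‑methylpent‑3‑enal
Conditions: Dess–Martin periodinane, CH2Cl2, 0 °C → rt; used at once
Reagents that add atoms: none
Why: Dess–Martin oxidation under non‑basic conditions should give the β,γ‑unsaturated aldehyde without moving the double bond into conjugation.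

**Step 9**
Reactants: 13 (1S,2R,3R,4R,6S)‑1‑methyl‑2‑(triethylsilyloxy)‑4‑[1‑(trifluoromethanesulfonyloxy)ethenyl]‑7‑oxabicyclo[4.1.0]heptan‑3‑yl (2R)‑2‑methylbutanoate; 15 4‑methylpent‑3‑enal
Product: 17 (1S,2R,3R,4S,6S)‑4‑[(3S)‑3‑hydroxy‑6‑methylhepta‑1,5‑dien‑2‑yl]‑1‑methyl‑2‑(triethylsilyloxy)‑7‑oxabicyclo[4.1.0]heptan‑3‑yl (2R)‑2‑methylbutanoate, via alkenylchromium(III) species 16 (not isolated)
Conditions: CrCl2 (4 equiv), chiral 4‑isopropyl‑oxazoline aryl methanesulfonamide ligand (enantiomer that directs Re‑face addition, sense to be confirmed on a model aldehyde), Et3N, THF, rt; then NiCl2 (cat.), 13, 15 (2 equiv), rt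
Reagents that add atoms: none
Why: Ni(0), formed from NiCl2 by Cr(II), inserts into the alkenyl C7–OTf bond of 13 and transmetalates to Cr(III); the resulting σ‑alkenylchromium 16, carrying the chiral sulfonamide, adds to the aldehyde carbon C8 of 15 through a chromium‑centred closed transition state, forming the C7–C8 bond and, after work‑up, the C8 carbinol. The closest known reaction type is the Nozaki–Hiyama–Kishi coupling of 2‑triflyloxy‑1‑alkenes with aldehydes in its ligand‑controlled asymmetric form with oxazoline–sulfonamide ligands on chromium. No ring is closed; the step joins the ring half (five stereocentres, ester, oxirane) to the C6 side‑chain half and completes the C15 skeleton. The only new stereocentre, C8, is set by the chromium‑bound ligand through addition to the Re face of the aldehyde (8S); the resident C4 centre stands 1,3 to C8 and should exert only a weak bias, and the α‑unbranched aldehyde has none. The step needs chemoselectivity for the aldehyde over the C5 ester, the oxirane and the silyl ether, which is inherent to organochromium(III) reagents; the position of C7=C14 is fixed by the kinetic enol triflate and kept because σ‑alkenylchromium species do not isomerise, and the non‑basic medium should leave C4 and the β,γ‑unsaturated aldehyde unisomerised.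

**Step 10**
Reactants: 17 (1S,2R,3R,4S,6S)‑4‑[(3S)‑3‑hydroxy‑6‑methylhepta‑1,5‑dien‑2‑yl]‑1‑methyl‑2‑(triethylsilyloxy)‑7‑oxabicyclo[4.1.0]heptan‑3‑yl (2R)‑2‑methylbutanoate; 18 angelic acid
Product: 20 (1S,2R,3R,4S,6S)‑1‑methyl‑4‑[(3S)‑6‑methyl‑3‑[(2Z)‑2‑methylbut‑2‑enoyloxy]hepta‑1,5‑dien‑2‑yl]‑2‑(triethylsilyloxy)‑7‑oxabicyclo[4.1.0]heptan‑3‑yl (2R)‑2‑methylbutanoate, via mixed anhydride 19 (not isolated)
Conditions: 18, 2,4,6‑trichlorobenzoyl chloride, Et3N, toluene, rt; then 17, toluene, 80 °C (no DMAP)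
Reagents that add atoms: none
Why: Yamaguchi esterification through the preformed mixed anhydride, without a nucleophilic catalyst that would isomerise angelate to tiglate by addition–elimination, should acylate the only free hydroxyl (C8–OH) with the Z geometry kept; no stereocentre is formed.

**Step 11**
Reactants: 20 (1S,2R,3R,4S,6S)‑1‑methyl‑4‑[(3S)‑6‑methyl‑3‑[(2Z)‑2‑methylbut‑2‑enoyloxy]hepta‑1,5‑dien‑2‑yl]‑2‑(triethylsilyloxy)‑7‑oxabicyclo[4.1.0]heptan‑3‑yl (2R)‑2‑methylbutanoate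
Product: 21 (1S,2R,3R,4S,6S)‑4‑[(3S)‑4‑[(2R)‑3,3‑dimethyloxiran‑2‑yl]‑3‑[(2Z)‑2‑methylbut‑2‑enoyloxy]but‑1‑en‑2‑yl]‑1‑methyl‑2‑(triethylsilyloxy)‑7‑oxabicyclo[4.1.0]heptan‑3‑yl (2R)‑2‑methylbutanoate
Conditions: D‑fructose‑derived ketone catalyst (cat.), Oxone, K2CO3, Bu4NHSO4 (cat.), MeCN/dimethoxymethane/aq. buffer (pH ≈ 10.5), 0 °C
Reagents that add atoms: potassium peroxymonosulfate (active component of Oxone), [K+].[O-]S(=O)(=O)OO
Why: Shi asymmetric epoxidation: the chiral dioxirane should epoxidise the electron‑rich trisubstituted C10=C11 alkene through the spiro transition state that gives (R)‑oxiranes from R–CH=CMe2 olefins, so C10 is set by the catalyst, while the allylic‑ester C7=C14 alkene and the angelate are electronically deactivated.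

**Step 12**
Reactants: 21 (1S,2R,3R,4S,6S)‑4‑[(3S)‑4‑[(2R)‑3,3‑dimethyloxiran‑2‑yl]‑3‑[(2Z)‑2‑methylbut‑2‑enoyloxy]but‑1‑en‑2‑yl]‑1‑methyl‑2‑(triethylsilyloxy)‑7‑oxabicyclo[4.1.0]heptan‑3‑yl (2R)‑2‑methylbutanoate
Product: 22 (1R,2R,3R,4S,6S)‑4‑[(3S)‑4‑[(2R)‑3,3‑dimethyloxiran‑2‑yl]‑3‑[(2Z)‑2‑methylbut‑2‑enoyloxy]but‑1‑en‑2‑yl]‑2‑hydroxy‑1‑methyl‑7‑oxabicyclo[4.1.0]heptan‑3‑yl (2R)‑2‑methylbutanoate (target)
Conditions: Et3N·3HF, THF, rt
Reagents that add atoms: none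
Why: Fluoride‑mediated desilylation with near‑neutral Et3N·3HF should remove the triethylsilyl group without forming a free alkoxide (no C5→C6 acyl migration) or strong acid (both oxiranes survive), giving the target.

**Compound list**
1 | (R)‑(−)‑carvone, (5R)‑2‑methyl‑5‑(prop‑1‑en‑2‑yl)cyclohex‑2‑en‑1‑one | C=C(C)[C@@H]1CC=C(C)C(=O)C1 | starting material
2 | potassium dienolate of 1 (cross‑conjugated, kinetic) | C=C(C)[C@@H]1CC=C(C)C([O-])=C1.[K+] | intermediate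
3 | (5S,6S)‑6‑hydroxy‑2‑methyl‑5‑(prop‑1‑en‑2‑yl)cyclohex‑2‑en‑1‑one (OH trans to isopropenyl) | C=C(C)[C@@H]1CC=C(C)C(=O)[C@H]1O | intermediate
4 | (2R)‑2‑methylbutanoic acid | CC[C@@H](C)C(=O)O | starting material
5 | alkoxytriphenylphosphonium (2R)‑2‑methylbutanoate ion pair from 3 | C=C(C)[C@@H]1CC=C(C)C(=O)[C@H]1O[P+](c2ccccc2)(c2ccccc2)c2ccccc2.CC[C@@H](C)C(=O)[O-] | intermediate
6 | (1R,6S)‑3‑methyl‑2‑oxo‑6‑(prop‑1‑en‑2‑yl)cyclohex‑3‑en‑1‑yl (2R)‑2‑methylbutanoate (acyloxy cis to isopropenyl) | C=C(C)[C@@H]1CC=C(C)C(=O)[C@@H]1OC(=O)[C@H](C)CC | intermediate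
7 | (1R,2S,6S)‑2‑hydroxy‑3‑methyl‑6‑(prop‑1‑en‑2‑yl)cyclohex‑3‑en‑1‑yl (2R)‑2‑methylbutanoate (all‑cis) | C=C(C)[C@@H]1CC=C(C)[C@H](O)[C@@H]1OC(=O)[C@H](C)CC | intermediate
8 | (1R,2R,3R,4S,6S)‑2‑hydroxy‑1‑methyl‑4‑(prop‑1‑en‑2‑yl)‑7‑oxabicyclo[4.1.0]heptan‑3‑yl (2R)‑2‑methylbutanoate | C=C(C)[C@@H]1C[C@@H]2O[C@]2(C)[C@H](O)[C@@H]1OC(=O)[C@H](C)CC | intermediate
9 | (1S,2R,3R,4S,6S)‑1‑methyl‑4‑(prop‑1‑en‑2‑yl)‑2‑(triethylsilyloxy)‑7‑oxabicyclo[4.1.0]heptan‑3‑yl (2R)‑2‑methylbutanoate | C=C(C)[C@@H]1C[C@@H]2O[C@]2(C)[C@H](O[Si](CC)(CC)CC)[C@@H]1OC(=O)[C@H](C)CC | intermediate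
10 | secondary ozonide of 9 (3‑methyl‑1,2,4‑trioxolan‑3‑yl on C4, epimeric at the trioxolane carbon) | CC3(OCOO3)[C@@H]1C[C@@H]2O[C@]2(C)[C@H](O[Si](CC)(CC)CC)[C@@H]1OC(=O)[C@H](C)CC | intermediate
11 | (1S,2R,3R,4R,6S)‑4‑acetyl‑1‑methyl‑2‑(triethylsilyloxy)‑7‑oxabicyclo[4.1.0]heptan‑3‑yl (2R)‑2‑methylbutanoate | CC(=O)[C@@H]1C[C@@H]2O[C@]2(C)[C@H](O[Si](CC)(CC)CC)[C@@H]1OC(=O)[C@H](C)CC | intermediate
12 | potassium enolate of 11 (terminal, CH2=C(OK)–) | C=C([O-])[C@@H]1C[C@@H]2O[C@]2(C)[C@H](O[Si](CC)(CC)CC)[C@@H]1OC(=O)[C@H](C)CC.[K+] | intermediate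
13 | (1S,2R,3R,4R,6S)‑1‑methyl‑2‑(triethylsilyloxy)‑4‑[1‑(trifluoromethanesulfonyloxy)ethenyl]‑7‑oxabicyclo[4.1.0]heptan‑3‑yl (2R)‑2‑methylbutanoate | C=C(OS(=O)(=O)C(F)(F)F)[C@@H]1C[C@@H]2O[C@]2(C)[C@H](O[Si](CC)(CC)CC)[C@@H]1OC(=O)[C@H](C)CC | intermediate
14 | 4‑methylpent‑3‑en‑1‑ol | CC(C)=CCCO | starting material
15 | 4‑methylpent‑3‑enal | CC(C)=CCC=O | intermediate
16 | alkenylchromium(III) species from 13 (C7–CrCl2; sulfonamide ligand on Cr not drawn) | C=C([Cr](Cl)Cl)[C@@H]1C[C@@H]2O[C@]2(C)[C@H](O[Si](CC)(CC)CC)[C@@H]1OC(=O)[C@H](C)CC | intermediate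
17 | (1S,2R,3R,4S,6S)‑4‑[(3S)‑3‑hydroxy‑6‑methylhepta‑1,5‑dien‑2‑yl]‑1‑methyl‑2‑(triethylsilyloxy)‑7‑oxabicyclo[4.1.0]heptan‑3‑yl (2R)‑2‑methylbutanoate | C=C([C@H](CC=C(C)C)O)[C@@H]1C[C@@H]2O[C@]2(C)[C@H](O[Si](CC)(CC)CC)[C@@H]1OC(=O)[C@H](C)CC | intermediate
18 | angelic acid, (2Z)‑2‑methylbut‑2‑enoic acid | C/C=C(/C)C(=O)O | starting material
19 | angelic 2,4,6‑trichlorobenzoic anhydride | C/C=C(/C)C(=O)OC(=O)c1c(Cl)cc(Cl)cc1Cl | intermediate
20 | (1S,2R,3R,4S,6S)‑1‑methyl‑4‑[(3S)‑6‑methyl‑3‑[(2Z)‑2‑methylbut‑2‑enoyloxy]hepta‑1,5‑dien‑2‑yl]‑2‑(triethylsilyloxy)‑7‑oxabicyclo[4.1.0]heptan‑3‑yl (2R)‑2‑methylbutanoate | C=C([C@H](CC=C(C)C)OC(=O)/C(C)=C\C)[C@@H]1C[C@@H]2O[C@]2(C)[C@H](O[Si](CC)(CC)CC)[C@@H]1OC(=O)[C@H](C)CC | intermediate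
21 | (1S,2R,3R,4S,6S)‑4‑[(3S)‑4‑[(2R)‑3,3‑dimethyloxiran‑2‑yl]‑3‑[(2Z)‑2‑methylbut‑2‑enoyloxy]but‑1‑en‑2‑yl]‑1‑methyl‑2‑(triethylsilyloxy)‑7‑oxabicyclo[4.1.0]heptan‑3‑yl (2R)‑2‑methylbutanoate | C=C([C@H](C[C@H]1OC1(C)C)OC(=O)/C(C)=C\C)[C@@H]1C[C@@H]2O[C@]2(C)[C@H](O[Si](CC)(CC)CC)[C@@H]1OC(=O)[C@H](C)CC | intermediate
22 | (1R,2R,3R,4S,6S)‑4‑[(3S)‑4‑[(2R)‑3,3‑dimethyloxiran‑2‑yl]‑3‑[(2Z)‑2‑methylbut‑2‑enoyloxy]but‑1‑en‑2‑yl]‑2‑hydroxy‑1‑methyl‑7‑oxabicyclo[4.1.0]heptan‑3‑yl (2R)‑2‑methylbutanoate | C=C([C@H](C[C@H]1OC1(C)C)OC(=O)/C(C)=C\C)[C@@H]1C[C@@H]2O[C@]2(C)[C@H](O)[C@@H]1OC(=O)[C@H](C)CC | target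

**Step count and risks**
Total step count: 12. Longest linear sequence: 11 steps (steps 1–7 and 9–12 from 1; step 8 makes the second fragment).

Step 9 — the risk is insufficient facial discrimination at C8, because the ligand has to override whatever bias the ring half exerts and its sense on this substrate pair is unproven. The fallback sets out from 13 and 15: the coupling is run without the chiral ligand (CrCl2, cat. NiCl2, DMF, rt) and should give 17 mixed with its C8 epimer, the (3R)‑alcohol F1. The mixture is oxidised with Dess–Martin periodinane to the single α‑methylene ketone F2. Corey–Bakshi–Shibata reduction with the (R)‑methyl oxazaborolidine and catecholborane at low temperature, with the alkenyl arm as the large group, should then give the 8S alcohol and rejoin the route at 17.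

Step 2 — the risk is that SN2 displacement at the hindered ketol carbon is outrun by acylation with retention through an acyloxyphosphonium pathway, or by decomposition of the phosphonium salt. The fallback sets out from 3: mesylation (MsCl, Et3N, CH2Cl2, 0 °C) gives the α‑keto methanesulfonate F3. Displacement with cesium (2R)‑2‑methylbutanoate F4 (from 4 and Cs2CO3) and 18‑crown‑6 in toluene at 40–50 °C should give the inverted ester and rejoin the route at 6.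

Step 11 — the risk is incomplete catalyst control of the oxirane configuration at C10, competing oxidation of C7=C14, or base‑induced ester loss at pH 10.5 on the fully acylated substrate. The fallback installs the oxirane before the fragments are joined and sets out from 14 and 13. Shi epoxidation of 14 with the same ketone gives the epoxy alcohol F5, and Dess–Martin oxidation gives the epoxy aldehyde F6, used at once. The Ni/Cr coupling of step 9 with 13 gives the epoxy allylic alcohol F7, and angeloylation through 19 as in step 10 rejoins the route at 21.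

**Further compounds**
F1 | step 9 | (1S,2R,3R,4S,6S)‑4‑[(3R)‑3‑hydroxy‑6‑methylhepta‑1,5‑dien‑2‑yl]‑1‑methyl‑2‑(triethylsilyloxy)‑7‑oxabicyclo[4.1.0]heptan‑3‑yl (2R)‑2‑methylbutanoate | C=C([C@@H](CC=C(C)C)O)[C@@H]1C[C@@H]2O[C@]2(C)[C@H](O[Si](CC)(CC)CC)[C@@H]1OC(=O)[C@H](C)CC
F2 | step 9 | (1S,2R,3R,4S,6S)‑1‑methyl‑4‑(6‑methyl‑3‑oxohepta‑1,5‑dien‑2‑yl)‑2‑(triethylsilyloxy)‑7‑oxabicyclo[4.1.0]heptan‑3‑yl (2R)‑2‑methylbutanoate | C=C(C(=O)CC=C(C)C)[C@@H]1C[C@@H]2O[C@]2(C)[C@H](O[Si](CC)(CC)CC)[C@@H]1OC(=O)[C@H](C)CC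
F3 | step 2 | (1S,6S)‑3‑methyl‑2‑oxo‑6‑(prop‑1‑en‑2‑yl)cyclohex‑3‑en‑1‑yl methanesulfonate | C=C(C)[C@@H]1CC=C(C)C(=O)[C@H]1OS(C)(=O)=O
F4 | step 2 | cesium (2R)‑2‑methylbutanoate | CC[C@@H](C)C(=O)[O-].[Cs+]
F5 | step 11 | 2‑[(2R)‑3,3‑dimethyloxiran‑2‑yl]ethan‑1‑ol | OCC[C@H]1OC1(C)C
F6 | step 11 | 2‑[(2R)‑3,3‑dimethyloxiran‑2‑yl]acetaldehyde | O=CC[C@H]1OC1(C)C
F7 | step 11 | (1S,2R,3R,4S,6S)‑4‑[(3S)‑4‑[(2R)‑3,3‑dimethyloxiran‑2‑yl]‑3‑hydroxybut‑1‑en‑2‑yl]‑1‑methyl‑2‑(triethylsilyloxy)‑7‑oxabicyclo[4.1.0]heptan‑3‑yl (2R)‑2‑methylbutanoate | C=C([C@H](C[C@H]1OC1(C)C)O)[C@@H]1C[C@@H]2O[C@]2(C)[C@H](O[Si](CC)(CC)CC)[C@@H]1OC(=O)[C@H](C)CC
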